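## Analysis of the target

The target (22 below) is a 6β-acetoxy-9α,13;15,16-diepoxylabd-14-ene. It is a trans-decalin (rings A and B; labdane numbering C1–C10, gem-dimethyl on C4, acetoxy on C6, methyl on C8, angular methyl on C10). C9 is the spiro atom of a tetrahydrofuran (O, C9, C11, C12, C13), and C13 is in turn the spiro atom of a 2,3-dihydrofuran (C13, C14=C15, O, C16).

Six stereocenters must be set, (5S,6R,8R,9R,10S,13R). H5 is α and trans to the β-methyl on C10. The acetoxy group is β and axial, syn to the axial methyls on C4 and C10. The C8 methyl is α and equatorial. The C9 oxygen is α and C11 is β. At C13, the CH2O carbon C16 lies on the C8 side of the tetrahydrofuran and C14 on the C10 side.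

C9 and C10 are adjacent fully substituted carbons. C13 is a quaternary center three bonds from the nearest stereocenter, so the decalin cannot control it.

The sensitive unit is the cyclic enol ether. C13 is allylic to it and also carries the tetrahydrofuran oxygen, so acid ionizes the C13–O bond and the ring aromatizes to a 3-substituted furan. The hindered acetate is the only base-labile group.

The hard points are therefore: an acid-free, late formation of the dihydrofuran; control of C13; the correct oxygen face at C9; and an enantioselective entry to a 4,4,8,10-tetramethyldecalin oxygenated at C6 and C9.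

The strategy rests on ring B. C6 and C9 are 1,4 to each other and C8 and C10 each carry a methyl, which is the pattern of 2,6-dimethyl-1,4-benzoquinone. Ring A, with the gem-dimethyl C4 next to the ring-fusion carbon C5, is then the four-carbon diene partner.

## Retrosynthetic reasoning

**22 to 21.** The C14=C15 enol ether is traced back to a C14 hydroxyl in 21. Dehydration comes last because every later operation would have to tolerate the acid-labile allylic spiro ether. Its regiochemistry is forced: C13 is quaternary, so only C15 carries β-hydrogens.

**21 to 19 (through 20).** The O–C13 bond of the tetrahydrofuran is cut. Forward, the tertiary 9α-hydroxyl opens a C13–C14 epoxide (20) at its tertiary carbon in a 5-exo mode with inversion. This transfers the configuration of the epoxide to C13 and leaves the C14 hydroxyl needed for the last step. The epoxide comes from reagent-controlled epoxidation of the dihydrofuran alkene of 19, because no substrate element is close enough to control C13.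

**19 to 18.** The ring double bond C13=C14 is cut by a metathesis transform. This reveals a 1,1-disubstituted alkene and an allyl ether in 18, both carried by one simple side-chain reagent.

**18 to 17 to 12 and 15.** The acetate is removed (17), then the C11–C12 bond is cut. The forward reaction is opening of spiro epoxide 12 at its CH2 carbon by the allylic Grignard reagent 16, made from chloride 15. The cut is placed here and not at C9–C11 because reagents approach C9 anti to the axial C10 methyl. A carbon nucleophile adding to a C9 ketone would therefore most likely end up α with the oxygen β, the reverse of what is needed. Opening an epoxide whose oxygen is already α keeps C9 untouched. Reagent 16 is symmetric across its allyl unit, so attack through either terminus gives the same product.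

**12 to 11 to 10.** The C9–O bond is cut (epoxidation of exocyclic alkene 11 from the α-face), then C9=C11 (methylenation of ketone 10). The oxygen is thus delivered to C9 from the less hindered face.

**10 to 8 (through 9).** The C2 methylene is traced to the silyl enol ether of 8 via dithioketal 9. The C2 oxygen is a relic of the cycloaddition and is removed as soon as C6 is no longer a ketone, so that only the very hindered C9 carbonyl remains as a bystander.

**8 to 7 to 6 to 5.** The C6 carbinol comes from hydride addition to the less hindered ketone of 7 from the α-face. The trans ring fusion and the equatorial C8 methyl of 7 come from equilibration of cis-dione 6 through its two enolizable centers. Dione 6 comes from reduction of the enedione double bond of 5.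

**5 to 3 and 4.** The C1–C10 and C4–C5 bonds of ring A are cut in a Diels–Alder transform, giving silyloxydiene 3 and quinone 4. One step then creates ring A, the C10 quaternary stereocenter, the gem-dimethyl carbon, both ring B oxygens and the C8 methyl. The price is a cis ring fusion and an extra oxygen at C2, both corrected by the short operations above.

**3 to 1 and 2; 15 to 13 and 14.** Diene 3 is the kinetic silyl dienol ether of mesityl oxide 1 with silyl triflate 2. Chloride 15 is the mono-allyl ether from dichloride 13 and allyl alcohol 14.

## Alternatives that were turned down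

**Alternative 1:** The tetrahydrofuran is cut at C11–C12 and O–C9, dividing the molecule into exocyclic alkene A2 and iodohydrin A3 (C12–C16, with C13 already configured). Their union gives the protected 9,13-epoxide A1.

- Forward key step: a C12 radical from A3 adds to the CH2 end of the C9=C11 bond of A2; the tertiary C9 radical is turned into an iodide or cation, and the C13 hydroxyl closes the ring.
- For it: it is convergent, it forms the ring in one operation, and C13 comes from a small fragment of fixed configuration. On these two points it is stronger than the chosen route, which sets C13 late by a reagent-controlled epoxidation.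
- Against it:
  - C9 is created when an oxygen tethered through C11–C12–C13 captures a planar C9. The tether can reach either face, and nothing enforces α-attack.
  - A cation at C9 next to the quaternary C10 invites methyl migration or proton loss to an alkene.
  - After the key step, two deprotections, an oxidation to the lactol and a dehydration are still needed.
  - A2 is simply the acetate of compound 11, so this plan still needs an enantioselective decalin synthesis of the length of steps 1 to 8.
- In its place the chosen strategy offers a closed-shell, sterically dictated creation of C9 (step 9), one step from ring closure to target, and a decalin built in one catalytic step from two commodity chemicals.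

**Alternative 2:** Both carbocycles are cut at C5–C10 and C6–C7, unfolding the decalin into the acyclic nitro dienone A5. A chiral primary-amine cascade returns the nitro decalone A4.

- Forward key step: the amine condenses with the C9 ketone to a cross-conjugated dienamine. Its C10 adds to the nitroalkene carbon C5 (ring A), and the nitronate carbon C6 then adds to C7 of the activated enone (ring B).
- For it: it is metal-free, it creates C5, C6, C8 and C10 in one flask, and it gives the trans ring fusion directly. Here it is stronger than the chosen route, which must epimerize C5 and remove an oxygen at C2.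
- Against it:
  - The first bond joins a fully substituted dienamine carbon to a nitroalkene carbon that is neopentyl (next to C4). C5 would be formed between two quaternary carbons in the selectivity-determining step.
  - Condensation of a primary amine with an α-branched, α′-alkenyl ketone is slow, and both acceptors can polymerize.
  - The nitro group sits α on C6, so a Nef reaction, a reduction and an acetylation are needed to reach the 6β-acetate. That returns to a 6-ketone like the one the chosen route has from the start.
  - A5 itself needs a linear synthesis of several steps.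
- The chosen strategy puts its most hindered bond (C4–C5) second in an asynchronous cycloaddition, onto a CH carbon, and takes both partners from the shelf.

**Alternative 3:** Ring B and the tetrahydrofuran are cut at C9–C10 and O–C13, giving the monocyclic epoxy ketone A7. A Lewis-acid-triggered bicyclization returns the tricyclic 5-ene A6.

- Forward key step: the ketone oxygen opens the 2,2-disubstituted epoxide at C13. The resulting five-membered oxocarbenium ion is attacked at C9 by C10 of the tetrasubstituted ring A alkene, and loss of a C6 proton leaves the 5,6-alkene.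
- For it: the tetrahydrofuran, ring B and the C9/C10 quaternary pair are made in one step, and C13 comes from a preset epoxide. For the spiro core it is stronger in step economy than the chosen route.
- Against it:
  - The configurations at C9 and C10 depend on an untested Prins transition state that must form two adjacent quaternary centers on a hindered oxocarbenium ion.
  - The Lewis acid can rearrange the epoxide to an aldehyde before cyclization.
  - A7 needs two independent stereocenters (C8, which is α to the ketone and labile, and C13) set and matched separately.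
  - A6 has no oxygen at C6. Hydroboration from the α-face (5α-H, 6α-OH), oxidation, reduction to the 6β-alcohol and acetylation add four steps, before the C13 arms are turned into the dihydrofuran.
- The chosen strategy has both ring B oxygens in place from the quinone and relies on a cycloaddition class with direct precedent.

Key step: step 2

Assumption: the sense of induction of the two chiral catalysts (steps 2 and 14) is assigned from the accepted models (α-C–H···O complex of the quinone; spiro dioxirane transition state calibrated on 1-substituted cycloalkenes); if either delivers the opposite face, its mirror-image catalyst is used and nothing else in the route changes.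

Names of decalin intermediates use the labdane numbering defined above; α means the face opposite the C10 methyl.

## Route

Step 1
Reactants: 1 mesityl oxide (4-methylpent-3-en-2-one); 2 triisopropylsilyl trifluoromethanesulfonate
Product: 3 2-(triisopropylsilyloxy)-4-methylpenta-1,3-diene
Conditions: LDA, THF, −78 °C; then 2, −78 → 0 °C
Reagents that add atoms: none
Why: Kinetic deprotonation of the enone removes an α′-methyl proton, and O-silylation of the cross-conjugated lithium dienolate gives the 2-silyloxydiene (silyl enol ether formation); no stereocenter is formed.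

Step 2
Reactants: 3 2-(triisopropylsilyloxy)-4-methylpenta-1,3-diene; 4 2,6-dimethyl-1,4-benzoquinone
Product: 5 cis-fused enedione, (5R,10S)-4,4,8,10-tetramethyl-2-(triisopropylsilyloxy)decalin-2,7-diene-6,9-dione (5β-H, 10β-CH3; systematic name (4aR,8aS)-2,5,5,8a-tetramethyl-7-(triisopropylsilyloxy)-4a,5,8,8a-tetrahydronaphthalene-1,4-dione)
Conditions: N-protonated (R)-B-(o-tolyl)-α,α-diphenylprolinol oxazaborolidine, Tf2N salt (20 mol %), CH2Cl2, −78 → −40 °C
Reagents that add atoms: none
Why: The boron cation binds the C6 carbonyl of 4 (the one flanked by two C–H carbons), helped by an α-C–H···O contact, which lowers the LUMO of one C5=C10 bond and makes C10 its electrophilic β-carbon. The reaction is a concerted but asynchronous [4+2] cycloaddition of the type established for quinones and 2-silyloxydienes under oxazaborolidinium catalysis, with the bond from the diene CH2 terminus to C10 well advanced before the C(CH3)2 terminus closes on C5. Ring A is closed by this suprafacial six-membered cycloaddition, so the C10 methyl and the C5 hydrogen must emerge cis. The absolute configuration at C10 (and with it C5) is set by the catalyst, whose aryl group covers one face of the bound dienophile so that the diene adds to the C5-Re/C10-Si face. The regioselectivity needed is secured twice: the more nucleophilic diene terminus goes to the β-carbon of the complexed enone, and the hindered dimethyl terminus ends on the hydrogen-bearing carbon. The two C=C bonds of 4 are equivalent by symmetry, so no site selectivity is required, and because neither diene terminus becomes a stereocenter the endo or exo mode leaves no trace in 5. The demanding element is the fully substituted diene terminus, which is why the most Lewis-acidic (triflimide) form of the catalyst and a temperature ramp are specified.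

Step 3
Reactants: 5 cis-fused enedione
Product: 6 cis-fused dione, (5R,8R,10S)-4,4,8,10-tetramethyl-2-(triisopropylsilyloxy)decalin-2-ene-6,9-dione (5β-H, 8α-CH3; any 8-epimer present converges in step 4)
Conditions: Zn dust, AcOH, THF, 0 → 25 °C
Reagents that add atoms: none
Why: Dissolving-metal reduction of the ene-1,4-dione (two electron transfers and protonations at C7 and C8) saturates only the doubly activated C7=C8 bond; the hindered silyl enol ether survives the short exposure to AcOH.

Step 4
Reactants: 6 cis-fused dione
Product: 7 trans-fused dione, (5S,8R,10S)-4,4,8,10-tetramethyl-2-(triisopropylsilyloxy)decalin-2-ene-6,9-dione (5α-H, 8α-CH3)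
Conditions: DBU, toluene, 60 °C
Reagents that add atoms: none
Why: Base-mediated enolization equilibrates C5 (through the C6 ketone) and C8 (through the C9 ketone); the expected minimum is the trans-fused isomer, with both ring A bonds equatorial on ring B, and with the C8 methyl equatorial, since an 8β-methyl would be syn-diaxial to the C10 methyl. DBU is non-nucleophilic and leaves the silyl enol ether intact.

Step 5
Reactants: 7 trans-fused dione
Product: 8 (5S,6R,8R,10S)-6β-hydroxy-4,4,8α,10-tetramethyl-2-(triisopropylsilyloxy)-trans-decalin-2-en-9-one
Conditions: NaBH4, MeOH/CH2Cl2, −40 → 0 °C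
Reagents that add atoms: none
Why: Hydride reduction takes the C6 ketone because C9 lies between a quaternary and a tertiary carbon; the β-face of C6 is blocked by the syn-axial methyls on C4 and C10, so hydride enters from the α-face and gives the axial 6β-alcohol.

Step 6
Reactants: 8 silyloxy hydroxy ketone
Product: 9 (5S,6R,8R,10S)-6β-hydroxy-4,4,8α,10-tetramethyl-trans-decalin-2,9-dione 2-(ethane-1,2-diyl dithioketal)
Conditions: HS(CH2)2SH, BF3·OEt2, CH2Cl2, 0 → 25 °C
Reagents that add atoms: ethane-1,2-dithiol, SCCS
Why: Lewis-acid thioketalization: protonation of the silyl enol ether at C3 gives an oxocarbenium ion at C2 that is captured twice by the dithiol with loss of the silanol; the C9 ketone is too hindered to react.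

Step 7
Reactants: 9 dithioketal
Product: 10 (5S,6R,8R,10S)-6β-hydroxy-4,4,8α,10-tetramethyl-trans-decalin-9-one
Conditions: Raney Ni (deactivated in acetone), EtOH, 60 °C
Reagents that add atoms: none
Why: Reductive desulfurization (Mozingo reduction) replaces both C–S bonds by C–H and so removes the C2 oxygen function; the hindered ketone and the alcohol are not reduced by deactivated nickel.

Step 8
Reactants: 10 hydroxy ketone
Product: 11 (5S,6R,8R,10S)-4,4,8α,10-tetramethyl-9-methylene-trans-decalin-6β-ol
Conditions: Ph3PCH3Br, KOtBu (excess), toluene, 90 °C
Reagents that add atoms: methyltriphenylphosphonium bromide, [Br-].C[P+](c1ccccc1)(c1ccccc1)c1ccccc1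
Why: Wittig methylenation under forcing, potassium-alkoxide conditions is the standard answer to α-quaternary ketones; the 6-alkoxide is a spectator, and any enolization returns the equatorial C8 methyl.

Step 9
Reactants: 11 exocyclic alkene
Product: 12 (5S,6R,8R,9R,10S)-9α,11-epoxy-4,4,8α,10-tetramethyl-trans-decalin-6β-ol (spiro oxirane on C9, oxygen α, CH2 = C11 β)
Conditions: dimethyldioxirane, acetone, 0 °C
Reagents that add atoms: dimethyldioxirane, CC1(C)OO1
Why: Electrophilic epoxidation by a dioxirane is sterically controlled and comes from the α-face, anti to the axial methyl on the neighboring C10, which sets C9 with oxygen α and C11 β. The neutral medium protects the tertiary spiro epoxide from rearrangement.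

Step 10
Reactants: 13 3-chloro-2-(chloromethyl)prop-1-ene; 14 allyl alcohol (prop-2-en-1-ol)
Product: 15 3-(allyloxy)-2-(chloromethyl)prop-1-ene
Conditions: 14, NaH, THF, 0 °C; then 13 (excess), 0 → 25 °C
Reagents that add atoms: none
Why: Williamson ether synthesis by substitution at one allylic chloride; the excess of 13 suppresses the bis-ether.

Step 11
Reactants: 12 spiro epoxide; 15 3-(allyloxy)-2-(chloromethyl)prop-1-ene
Product: 17 (5S,6R,8R,9R,10S)-9β-{3-[(allyloxy)methyl]but-3-en-1-yl}-4,4,8α,10-tetramethyl-trans-decalin-6β,9α-diol, via Grignard reagent 16 (not isolated)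
Conditions: 15, Mg, THF, 0 °C; then CuI (10 mol %), 12, THF, −30 → 0 °C
Reagents that add atoms: none
Why: Copper-catalysed substitution opens the epoxide at its CH2 carbon (C11) and forms C11–C12 without touching the C9–O bond, so the 9α-oxygen is retained as the tertiary alcohol. The allyl unit of 16 is symmetric, so both termini give the same product; one further equivalent of 16 is consumed by the free 6-hydroxyl.

Step 12
Reactants: 17 diol
Product: 18 (5S,6R,8R,9R,10S)-6β-acetoxy-9β-{3-[(allyloxy)methyl]but-3-en-1-yl}-4,4,8α,10-tetramethyl-trans-decalin-9α-ol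
Conditions: Ac2O, DMAP, pyridine, 40 °C
Reagents that add atoms: acetic anhydride, CC(=O)OC(C)=O
Why: DMAP-catalysed acylation esterifies the secondary 6β-hydroxyl; the tertiary, axial 9α-hydroxyl does not react.

Step 13
Reactants: 18 acetate diene
Product: 19 (5S,6R,8R,9R,10S)-6β-acetoxy-9β-[2-(2,5-dihydrofuran-3-yl)ethyl]-4,4,8α,10-tetramethyl-trans-decalin-9α-ol
Conditions: second-generation Grubbs catalyst (5 mol %), CH2Cl2, 40 °C
Reagents that add atoms: none
Why: Ring-closing metathesis of the 1,1-disubstituted alkene with the allyl ether gives the five-membered trisubstituted cyclic alkene C13=C14 with loss of ethylene; the tertiary alcohol and acetate are inert.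

Step 14
Reactants: 19 dihydrofuran alcohol
Product: 21 (5S,6R,8R,9R,10S,13S,14S)-6β-acetoxy-9α,13;15,16-diepoxylabdan-14-ol, via epoxide 20 (not isolated)
Conditions: L-fructose-derived Shi ketone (mirror image of the D-fructose catalyst, 30 mol %), KHSO5 (as Oxone), K2CO3, Bu4NHSO4, Na2B4O7 buffer, MeCN/CH2(OMe)2/H2O, 0 °C; then CSA (10 mol %), CH2Cl2, 0 °C
Reagents that add atoms: potassium peroxymonosulfate, [K+].OOS(=O)(=O)[O-]
Why: Shi epoxidation: the chiral dioxirane delivers oxygen to one face of the trisubstituted alkene under reagent control (the substrate stereocenters are too remote to interfere), giving the (13R,14S)-epoxide 20. Acid then lets the 9α-hydroxyl open it at the tertiary C13 in a 5-exo mode with inversion, which closes the tetrahydrofuran and fixes C13; the C14 carbinol keeps its C–O bond.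

Step 15
Reactants: 21 dispiro alcohol
Product: 22 (5S,6R,8R,9R,10S,13R)-6β-acetoxy-9α,13;15,16-diepoxylabd-14-ene (target)
Conditions: Burgess reagent, Et3N (cat.), toluene, 70 °C
Reagents that add atoms: none
Why: Burgess dehydration (syn-elimination of the sulfamate ester) can only use the hydrogens on C15 because C13 is quaternary, so the 2,3-dihydrofuran is the sole alkene regiochemistry. The non-acidic medium preserves the allylic spiro ether and the acetate.

## Compound list

1 | mesityl oxide (4-methylpent-3-en-2-one) | CC(=O)C=C(C)C | starting material
2 | triisopropylsilyl trifluoromethanesulfonate | CC(C)[Si](OS(=O)(=O)C(F)(F)F)(C(C)C)C(C)C | starting material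
3 | 2-(triisopropylsilyloxy)-4-methylpenta-1,3-diene | C=C(O[Si](C(C)C)(C(C)C)C(C)C)C=C(C)C | intermediate
4 | 2,6-dimethyl-1,4-benzoquinone | CC1=CC(=O)C=C(C)C1=O | starting material
5 | (5R,10S)-cis-fused enedione, 4,4,8,10-tetramethyl-2-(triisopropylsilyloxy)decalin-2,7-diene-6,9-dione | O=C1C=C(C)C(=O)[C@@]2(C)CC(O[Si](C(C)C)(C(C)C)C(C)C)=CC(C)(C)[C@@H]12 | intermediate
6 | (5R,8R,10S)-cis-fused 4,4,8,10-tetramethyl-2-(triisopropylsilyloxy)decalin-2-ene-6,9-dione | O=C1C[C@@H](C)C(=O)[C@@]2(C)CC(O[Si](C(C)C)(C(C)C)C(C)C)=CC(C)(C)[C@@H]12 | intermediate
7 | (5S,8R,10S)-trans-fused 4,4,8,10-tetramethyl-2-(triisopropylsilyloxy)decalin-2-ene-6,9-dione | O=C1C[C@@H](C)C(=O)[C@@]2(C)CC(O[Si](C(C)C)(C(C)C)C(C)C)=CC(C)(C)[C@H]12 | intermediate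
8 | (5S,6R,8R,10S)-6β-hydroxy-4,4,8α,10-tetramethyl-2-(triisopropylsilyloxy)-trans-decalin-2-en-9-one | O[C@@H]1C[C@@H](C)C(=O)[C@@]2(C)CC(O[Si](C(C)C)(C(C)C)C(C)C)=CC(C)(C)[C@H]12 | intermediate
9 | (5S,6R,8R,10S)-6β-hydroxy-4,4,8α,10-tetramethyl-trans-decalin-2,9-dione 2-(ethane-1,2-diyl dithioketal) | O[C@@H]1C[C@@H](C)C(=O)[C@@]2(C)CC3(SCCS3)CC(C)(C)[C@H]12 | intermediate
10 | (5S,6R,8R,10S)-6β-hydroxy-4,4,8α,10-tetramethyl-trans-decalin-9-one | O[C@@H]1C[C@@H](C)C(=O)[C@@]2(C)CCCC(C)(C)[C@H]12 | intermediate
11 | (5S,6R,8R,10S)-4,4,8α,10-tetramethyl-9-methylene-trans-decalin-6β-ol | O[C@@H]1C[C@@H](C)C(=C)[C@@]2(C)CCCC(C)(C)[C@H]12 | intermediate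
12 | (5S,6R,8R,9R,10S)-9α,11-epoxy-4,4,8α,10-tetramethyl-trans-decalin-6β-ol (spiro oxirane at C9) | O[C@@H]1C[C@@H](C)[C@]3(CO3)[C@@]2(C)CCCC(C)(C)[C@H]12 | intermediate
13 | 3-chloro-2-(chloromethyl)prop-1-ene | C=C(CCl)CCl | starting material
14 | allyl alcohol (prop-2-en-1-ol) | C=CCO | starting material
15 | 3-(allyloxy)-2-(chloromethyl)prop-1-ene | C=CCOCC(=C)CCl | intermediate
16 | {2-[(allyloxy)methyl]prop-2-en-1-yl}magnesium chloride | C=CCOCC(=C)C[Mg]Cl | intermediate
17 | (5S,6R,8R,9R,10S)-9β-{3-[(allyloxy)methyl]but-3-en-1-yl}-4,4,8α,10-tetramethyl-trans-decalin-6β,9α-diol | O[C@@H]1C[C@@H](C)[C@](O)(CCC(=C)COCC=C)[C@@]2(C)CCCC(C)(C)[C@H]12 | intermediate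
18 | (5S,6R,8R,9R,10S)-6β-acetoxy-9β-{3-[(allyloxy)methyl]but-3-en-1-yl}-4,4,8α,10-tetramethyl-trans-decalin-9α-ol | CC(=O)O[C@@H]1C[C@@H](C)[C@](O)(CCC(=C)COCC=C)[C@@]2(C)CCCC(C)(C)[C@H]12 | intermediate
19 | (5S,6R,8R,9R,10S)-6β-acetoxy-9β-[2-(2,5-dihydrofuran-3-yl)ethyl]-4,4,8α,10-tetramethyl-trans-decalin-9α-ol | CC(=O)O[C@@H]1C[C@@H](C)[C@](O)(CCC3=CCOC3)[C@@]2(C)CCCC(C)(C)[C@H]12 | intermediate
20 | (13R,14S)-13,14-epoxide of 19 (side chain ends in a 1-substituted 3,6-dioxabicyclo[3.1.0]hexane) | CC(=O)O[C@@H]1C[C@@H](C)[C@](O)(CC[C@@]34COC[C@@H]3O4)[C@@]2(C)CCCC(C)(C)[C@H]12 | intermediate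
21 | (5S,6R,8R,9R,10S,13S,14S)-6β-acetoxy-9α,13;15,16-diepoxylabdan-14-ol | CC(=O)O[C@@H]1C[C@@H](C)[C@]2(CC[C@]3([C@@H](O)COC3)O2)[C@@]2(C)CCCC(C)(C)[C@H]12 | intermediate
22 | (5S,6R,8R,9R,10S,13R)-6β-acetoxy-9α,13;15,16-diepoxylabd-14-ene | CC(=O)O[C@@H]1C[C@@H](C)[C@]2(CC[C@]3(C=COC3)O2)[C@@]2(C)CCCC(C)(C)[C@H]12 | target

## Step count and least certain steps

Total step count: 15. Longest linear sequence: 14 steps (steps 1 to 9 and 11 to 15); step 10 is a one-step side branch.

**Step 2 (key step).** The most likely failure is that the second bond, from the fully substituted diene terminus to C5, forms too slowly at the temperatures where the catalyst is selective. The reaction then leaves the concerted path after the first C1–C10 bond and ends, by silyl transfer, as an open Michael adduct; acid-promoted loss of the silyl group from the diene and lower enantioselectivity on warming are related risks.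
Fallback: accept the stepwise course and finish the annulation as a separate ring closure. It sets out from 3 and 4, which under the same catalyst would give the open adduct F1, (S)-6-methyl-6-(4-methyl-2-oxopent-3-en-1-yl)-2-methyl-4-(triisopropylsilyloxy)cyclohexa-2,4-dien-1-one; C10 is already set in the catalyst-controlled first addition. F1 is then closed by an intramolecular Mukaiyama–Michael addition of its silyl dienol ether carbon C5 to the β,β-dimethyl enone (catalytic Tf2NH, CH2Cl2, −78 °C, with silyl transfer to the new enolate), which returns to the route at compound 5. The configuration formed at C5 does not matter because step 4 equilibrates it.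

**Step 4.** The equilibrium may not lie far enough on the trans side, because the trans isomer carries the interaction of the equatorial C4 methyl with the C6 carbonyl in addition to the two axial methyls. Prolonged base may also erode the silyl enol ether.
Fallback: move the inversion one step earlier, to a system in which C5 is the only stereolabile center and ring B is nearly planar. It sets out from compound 5, which is equilibrated through its C5 dienolate (Et3N or DBU, CH2Cl2) to the trans-fused enedione F2, (5S,10S)-4,4,8,10-tetramethyl-2-(triisopropylsilyloxy)decalin-2,7-diene-6,9-dione. Reduction of F2 with Zn/AcOH, with C8 settling equatorial on the now trans-fused skeleton, comes back to the route at compound 7.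

**Step 11.** The epoxide carbon C11 is neopentyl-like, so substitution can be slow. Magnesium halide may then open the tertiary C9–O bond first, leading to a 1,2-hydride shift to the aldehyde or to migration of the C10 methyl.
Fallback: form the C11–C12 bond by a radical instead of a polar process. It sets out from compound 12, which is opened by iodide (LiI, AcOH, THF) to the iodohydrin F3, (5S,6R,8R,9R,10S)-9β-(iodomethyl)-4,4,8α,10-tetramethyl-trans-decalin-6β,9α-diol. Chloride 15 is converted with Bu3SnLi into the allylstannane F4, {2-[(allyloxy)methyl]prop-2-en-1-yl}tributylstannane. A Keck radical allylation of F3 with F4 (AIBN, benzene, 80 °C) comes back to the route at compound 17.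

**Step 14.** The two faces of the dihydrofuran alkene differ only through the remote decalin, so the outcome depends entirely on the chiral dioxirane. Its facial selectivity may be insufficient, and the alkene, with oxygen on both allylic carbons, may be epoxidized more slowly than the catalyst decomposes.
Fallback: set C13 by a Sharpless asymmetric epoxidation of an acyclic allylic alcohol and build the enol ether from an alkyne. It sets out from compound 12 and proceeds as follows:

- Compound 12 is opened with dilithiated 2-methylprop-2-en-1-ol (n-BuLi, TMEDA; CuI cat.) to the triol F5, (5S,6R,8R,9R,10S)-9β-[3-(hydroxymethyl)but-3-en-1-yl]-4,4,8α,10-tetramethyl-trans-decalin-6β,9α-diol.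
- Sharpless epoxidation (Ti(OiPr)4, L-(+)-diethyl tartrate, t-BuOOH, 4 Å sieves, −20 °C) gives the (13S)-epoxy alcohol F6.
- Primary-selective oxidation (TEMPO, PhI(OAc)2) gives the epoxy aldehyde F7.
- Ohira–Bestmann homologation gives the epoxy alkyne F8.
- CSA closes the tetrahydrofuran by invertive 5-exo opening to the ethynyl carbinol F9, (5S,6R,8R,9R,10S,13R)-13-ethynyl-9α,13-epoxy-14,15-dinorlabdane-6β,16-diol.
- Cycloisomerization of the homopropargylic alcohol through a molybdenum vinylidene (Mo(CO)6, Et3N, Et2O, hν) gives the deacetyl compound F10, (5S,6R,8R,9R,10S,13R)-9α,13;15,16-diepoxylabd-14-en-6β-ol.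
- Acetylation of F10 (Ac2O, DMAP, Et3N) comes back to the route at compound 22.

**Step 15.** The sulfamate sits on a neopentyl-type carbon flanked by two β-oxygens, so elimination may be slow. Ionization could instead trigger a 1,2-shift from C13, or the product could aromatize to the furan if the medium turns acidic.
Fallback: replace the dehydration by an oxidation and reduction sequence that never places a leaving group on sp3 C14. It sets out from compound 21, which is oxidized (Dess–Martin periodinane, NaHCO3) to the ketone F11, (5S,6R,8R,9R,10S,13S)-6β-acetoxy-9α,13;15,16-diepoxylabdan-14-one. Deprotonation at C15, the only enolizable position (KHMDS, PhNTf2, THF, −78 °C), gives the enol triflate F12, 6β-acetoxy-14-(trifluoromethanesulfonyloxy)-9α,13;15,16-diepoxylabd-14-ene. Its palladium-catalysed reduction (Pd(OAc)2, PPh3, Bu3N, HCO2H, DMF, 60 °C) comes back to the route at compound 22.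

## Further compounds

F1 | step 2 | (S)-6-methyl-6-(4-methyl-2-oxopent-3-en-1-yl)-2-methyl-4-(triisopropylsilyloxy)cyclohexa-2,4-dien-1-one (open Michael adduct) | CC(C)=CC(=O)C[C@@]1(C)C=C(O[Si](C(C)C)(C(C)C)C(C)C)C=C(C)C1=O
F2 | step 4 | (5S,10S)-trans-fused 4,4,8,10-tetramethyl-2-(triisopropylsilyloxy)decalin-2,7-diene-6,9-dione | O=C1C=C(C)C(=O)[C@@]2(C)CC(O[Si](C(C)C)(C(C)C)C(C)C)=CC(C)(C)[C@H]12
F3 | step 11 | (5S,6R,8R,9R,10S)-9β-(iodomethyl)-4,4,8α,10-tetramethyl-trans-decalin-6β,9α-diol | O[C@@H]1C[C@@H](C)[C@](O)(CI)[C@@]2(C)CCCC(C)(C)[C@H]12
F4 | step 11 | {2-[(allyloxy)methyl]prop-2-en-1-yl}tributylstannane | C=CCOCC(=C)C[Sn](CCCC)(CCCC)CCCC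
F5 | step 14 | (5S,6R,8R,9R,10S)-9β-[3-(hydroxymethyl)but-3-en-1-yl]-4,4,8α,10-tetramethyl-trans-decalin-6β,9α-diol | O[C@@H]1C[C@@H](C)[C@](O)(CCC(=C)CO)[C@@]2(C)CCCC(C)(C)[C@H]12
F6 | step 14 | (13S)-epoxy alcohol, 9β-{2-[(S)-2-(hydroxymethyl)oxiran-2-yl]ethyl}-4,4,8α,10-tetramethyl-trans-decalin-6β,9α-diol | O[C@@H]1C[C@@H](C)[C@](O)(CC[C@]3(CO)CO3)[C@@]2(C)CCCC(C)(C)[C@H]12
F7 | step 14 | epoxy aldehyde, 2-[2-(6β,9α-dihydroxy-4,4,8α,10-tetramethyl-trans-decalin-9β-yl)ethyl]oxirane-2-carbaldehyde | O[C@@H]1C[C@@H](C)[C@](O)(CC[C@]3(C=O)CO3)[C@@]2(C)CCCC(C)(C)[C@H]12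
F8 | step 14 | epoxy alkyne, 9β-[2-(2-ethynyloxiran-2-yl)ethyl]-4,4,8α,10-tetramethyl-trans-decalin-6β,9α-diol | O[C@@H]1C[C@@H](C)[C@](O)(CC[C@]3(C#C)CO3)[C@@]2(C)CCCC(C)(C)[C@H]12
F9 | step 14 | (5S,6R,8R,9R,10S,13R)-13-ethynyl-9α,13-epoxy-14,15-dinorlabdane-6β,16-diol | O[C@@H]1C[C@@H](C)[C@]2(CC[C@](CO)(C#C)O2)[C@@]2(C)CCCC(C)(C)[C@H]12
F10 | step 14 | (5S,6R,8R,9R,10S,13R)-9α,13;15,16-diepoxylabd-14-en-6β-ol | O[C@@H]1C[C@@H](C)[C@]2(CC[C@]3(C=COC3)O2)[C@@]2(C)CCCC(C)(C)[C@H]12
F11 | step 15 | (5S,6R,8R,9R,10S,13S)-6β-acetoxy-9α,13;15,16-diepoxylabdan-14-one | CC(=O)O[C@@H]1C[C@@H](C)[C@]2(CC[C@]3(C(=O)COC3)O2)[C@@]2(C)CCCC(C)(C)[C@H]12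
F12 | step 15 | 6β-acetoxy-14-(trifluoromethanesulfonyloxy)-9α,13;15,16-diepoxylabd-14-ene | CC(=O)O[C@@H]1C[C@@H](C)[C@]2(CC[C@]3(C(OS(=O)(=O)C(F)(F)F)=COC3)O2)[C@@]2(C)CCCC(C)(C)[C@H]12
A1 | alternative 1 | 6β-acetoxy-9α,13-epoxylabdane with tert-butyldimethylsilyl ether on C16 and p-methoxybenzyl ether on C15 | CC(=O)O[C@@H]1C[C@@H](C)[C@]2(CC[C@](CO[Si](C)(C)C(C)(C)C)(CCOCc3ccc(OC)cc3)O2)[C@@]2(C)CCCC(C)(C)[C@H]12
A2 | alternative 1 | 6β-acetoxy-4,4,8α,10-tetramethyl-9-methylene-trans-decalin | CC(=O)O[C@@H]1C[C@@H](C)C(=C)[C@@]2(C)CCCC(C)(C)[C@H]12
A3 | alternative 1 | chiral iodohydrin, 1-(tert-butyldimethylsilyloxy)-2-(iodomethyl)-4-(p-methoxybenzyloxy)butan-2-ol | IC[C@](CO[Si](C)(C)C(C)(C)C)(CCOCc1ccc(OC)cc1)O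
A4 | alternative 2 | trans-fused 6α-nitro-4,4,8α,10-tetramethyldecalin-9-one | [O-][N+](=O)[C@H]1C[C@@H](C)C(=O)[C@@]2(C)CCCC(C)(C)[C@H]12
A5 | alternative 2 | (E)-2,4,8,8-tetramethyl-10-nitrodeca-1,9-dien-3-one | C=C(C)C(=O)C(C)CCCC(C)(C)/C=C/[N+](=O)[O-]
A6 | alternative 3 | tricyclic 9α,13-epoxy-5-ene with C13 bearing CH2OH and CH2O-tert-butyldiphenylsilyl arms | C1C[C@@H](C)[C@]2(CC[C@](CO[Si](c3ccccc3)(c3ccccc3)C(C)(C)C)(CO)O2)[C@@]2(C)CCCC(C)(C)C=12
A7 | alternative 3 | epoxy ketone, 1-{2-[(tert-butyldiphenylsilyloxy)methyl]oxiran-2-yl}-4-methyl-6-(2,6,6-trimethylcyclohex-1-en-1-yl)hexan-3-one | CC1=C(CC[C@@H](C)C(=O)CC[C@@]2(CO[Si](c3ccccc3)(c3ccccc3)C(C)(C)C)CO2)C(C)(C)CCC1
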